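Ring A is not taken from an aromatic starting material but assembled around the pre-formed C8 side chain. It is a 2-alkylresorcinol in which C8 sits between C8a–O1 and C7–O7, exactly the pattern that a vinylketene and a siloxyalkyne produce with the two oxygens differentiated. One photochemical operation on a diazo enone and an (R)-siloxyalkyne (whose C2'' carbinol comes from an asymmetric propargylation) forms four ring bonds and delivers the phenol with free O1–H, silylated O7 and C4a as the only open ortho position. Ortho-formylation, chromone formation and a rhodium-catalysed asymmetric aryl addition then set C2, and one fluoride step unmasks the target.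

Key step: step 6

Conventions: flavanone numbering (O1, C2, C3, C4, C4a, C5–C8, C8a; side chain C1''–C4''; ring B primed). TBS = tert-butyldimethylsilyl, TIPS = triisopropylsilyl.

Remark: the catalyst antipodes in steps 1 and 13 are assigned by analogy with the usual facial preference of these catalyst classes (Re-face propargylation of aldehydes; S-configured biaryl bisphosphines giving (S)-3-arylcycloalkanones, which corresponds to 2S in a chromone) and are assumed to carry over to these substrates.

Step 1
Reactants: 1 methacrolein (2-methylprop-2-enal)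
Product: 3 (3R)-2-methylhex-1-en-5-yn-3-ol, via pinacol borate ester 2 (not isolated)
Conditions: allenylboronic acid pinacol ester (1.3 equiv), (R)-TRIP [(R)-3,3'-bis(2,4,6-triisopropylphenyl)-1,1'-binaphthyl-2,2'-diyl hydrogen phosphate, 10 mol %], 4 Å MS, cyclohexane/toluene, 0 °C to rt; aqueous NaHCO3 work-up
Reagents that add atoms: allenylboronic acid pinacol ester, C=C=CB1OC(C)(C)C(C)(C)O1
Why: Chiral phosphoric acid-catalysed asymmetric propargylation, in which the allenylboronate adds by SE2' through a closed six-membered transition state held by the phosphate, so that the (R)-catalyst should direct attack to the Re face of the enal and set the carbinol centre as R.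

Step 2
Reactants: 3 (3R)-2-methylhex-1-en-5-yn-3-ol
Product: 4 tert-butyl(dimethyl){[(3R)-2-methylhex-1-en-5-yn-3-yl]oxy}silane
Conditions: TBSCl, imidazole, DMF, rt
Reagents that add atoms: tert-butyldimethylsilyl chloride, CC(C)(C)[Si](C)(C)Cl
Why: Imidazole-promoted O-silylation of a secondary alcohol, which does not touch the stereocentre.

Step 3
Reactants: 4 tert-butyl(dimethyl){[(3R)-2-methylhex-1-en-5-yn-3-yl]oxy}silane
Product: 7 (4R)-4-(TBSO)-5-methyl-1-(TIPSO)hex-5-en-1-yne, via lithium acetylide 5 (not isolated), via lithium ynolate 6 (not isolated)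
Conditions: n-BuLi, THF, −78 °C; t-BuOOLi (from t-BuOOH and LiHMDS, THF, −78 °C), −78 to 0 °C; TIPSOTf, −78 to 0 °C
Reagents that add atoms: tert-butyl hydroperoxide, CC(C)(C)OO; triisopropylsilyl trifluoromethanesulfonate, CC(C)[Si](C(C)C)(C(C)C)OS(=O)(=O)C(F)(F)F
Why: Electrophilic oxygenation of a lithium acetylide by a lithium alkyl peroxide (oxenoid oxygen transfer) gives the ynolate, which the bulky silyl triflate traps on oxygen, and no enolisable β-silyloxy carbonyl compound is involved.

Step 4
Reactants: 8 methyl vinyl ketone (but-3-en-2-one)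
Product: 10 1,1,1-trifluorohex-5-ene-2,4-dione, via lithium dienolate 9 (not isolated)
Conditions: LiHMDS, THF, −78 °C; CF3CO2CH2CF3, −78 °C; aqueous HCl, extraction, crude product used at once
Reagents that add atoms: 2,2,2-trifluoroethyl trifluoroacetate, O=C(OCC(F)(F)F)C(F)(F)F
Why: Kinetic deprotonation of the methyl group gives the cross-conjugated lithium dienolate, which is C-acylated by the activated ester in a Claisen condensation that prepares the ketone for diazo transfer.

Step 5
Reactants: 10 1,1,1-trifluorohex-5-ene-2,4-dione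
Product: 11 1-diazobut-3-en-2-one
Conditions: MsN3, Et3N, H2O (1 equiv), MeCN, rt; aqueous NaOH wash; kept as a cold solution in the dark
Reagents that add atoms: methanesulfonyl azide, CS(=O)(=O)N=[N+]=[N-]
Why: Regitz diazo transfer to the activated 1,3-diketone with loss of the trifluoroacetyl group as the N-sulfonyl amide (detrifluoroacetylative diazo transfer), which avoids diazomethane that would add to the enone.

Step 6
Reactants: 7 (4R)-4-(TBSO)-5-methyl-1-(TIPSO)hex-5-en-1-yne; 11 1-diazobut-3-en-2-one
Product: 16 2-[(2R)-2-(TBSO)-3-methylbut-3-en-1-yl]-3-(TIPSO)phenol, via vinylketene 12 (not isolated), via 4-vinylcyclobutenone 13 (not isolated), via dienylketene 14 (not isolated), via cyclohexadienone 15 (not isolated)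
Conditions: 11 (1.5–2 equiv, added in portions), degassed ClCH2CH2Cl, hν (254 nm, low-pressure Hg lamp, quartz), rt; then 80 °C in the dark
Reagents that add atoms: none
Why: Irradiation expels N2 from 11 and the vinyl group shifts to the carbene carbon (Wolff rearrangement, forming C5–C6) to give vinylketene 12, whose electrophilic carbonyl carbon is attacked by the nucleophilic chain-bearing alkyne carbon of 7 in a regioselective [2+2] cycloaddition (C8–C8a and C6–C7) that gives cyclobutenone 13. Four-electron conrotatory opening of 13 gives dienylketene 14, and ring A closes by thermal disrotatory six-electron electrocyclisation between the ketene carbon and the vinyl terminus (C4a–C8a) to dienone 15, which tautomerises to phenol 16. The closest known reaction type is the Danheiser benzannulation of vinylketenes generated from diazo enones with trialkylsiloxyalkynes, which gives resorcinol monosilyl ethers. No stereocentre is created, since the sp3 ring carbon of 13 is transient, and the C2'' centre, separated from the alkyne by a methylene group, is not involved. The step needs regiocontrol in the cycloaddition and chemoselectivity for the alkyne over the isopropenyl group; the siloxy donor polarises the triple bond so that the chain carbon bonds to the ketene carbonyl carbon and makes the ynol ether far more reactive towards the ketene than the unactivated 1,1-disubstituted alkene, so the chain ends at C8 between free O1–H and silylated O7.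

Step 7
Reactants: 16 2-[(2R)-2-(TBSO)-3-methylbut-3-en-1-yl]-3-(TIPSO)phenol
Product: 17 2-hydroxy-3-[(2R)-2-(TBSO)-3-methylbut-3-en-1-yl]-4-(TIPSO)benzaldehyde
Conditions: MgCl2 (anhydrous), Et3N, (CH2O)n, THF, reflux; aqueous NH4Cl
Reagents that add atoms: paraformaldehyde (as formaldehyde), C=O
Why: Magnesium-mediated ortho-formylation (Casiraghi–Skattebøl type), in which the magnesium phenoxide delivers formaldehyde to C4a, the only open ortho carbon, and a second formaldehyde oxidises the benzylic alkoxide by hydride transfer.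

Step 8
Reactants: 17 2-hydroxy-3-[(2R)-2-(TBSO)-3-methylbut-3-en-1-yl]-4-(TIPSO)benzaldehyde
Product: 18 1-{2-hydroxy-3-[(2R)-2-(TBSO)-3-methylbut-3-en-1-yl]-4-(TIPSO)phenyl}prop-2-yn-1-ol (both carbinol epimers)
Conditions: HC≡CMgBr (3 equiv), THF, 0 °C to rt; saturated aqueous NH4Cl; crude product carried forward
Reagents that add atoms: ethynylmagnesium bromide, C#C[Mg]Br
Why: Grignard 1,2-addition to the aldehyde after the first equivalent has formed the magnesium phenoxide; the new carbinol centre is formed without control and is removed by oxidation in the next step.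

Step 9
Reactants: 18 1-{2-hydroxy-3-[(2R)-2-(TBSO)-3-methylbut-3-en-1-yl]-4-(TIPSO)phenyl}prop-2-yn-1-ol
Product: 21 8-[(2R)-2-(TBSO)-3-methylbut-3-en-1-yl]-7-(TIPSO)-4H-chromen-4-one, via ynone 19 (not isolated), via enaminone 20 (not isolated)
Conditions: MnO2, CH2Cl2, rt; filtration; Et2NH (1.2 equiv), EtOH, rt
Reagents that add atoms: none
Why: MnO2 oxidation of the benzylic propargylic alcohol gives the ynone, aza-Michael addition of the amine gives the enaminone, and intramolecular addition–elimination by the O1 phenol at the β-carbon closes the pyranone in the six-membered (endo) mode with release of the amine.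

Step 10
Reactants: 22 4-bromophenol; 23 prenyl bromide (1-bromo-3-methylbut-2-ene)
Product: 25 4-bromo-2,6-bis(3-methylbut-2-en-1-yl)phenol, via 4-bromo-2-prenylphenol 24 (not isolated)
Conditions: NaH (1.1 equiv), 23 (1.05 equiv), toluene, 0 °C to rt; then a second charge of NaH (1.1 equiv) and 23 (1.05 equiv) in the same flask, rt; aqueous NH4Cl
Reagents that add atoms: prenyl bromide (second equivalent of 23, which supplies the second C5 chain), CC(C)=CCBr
Why: Ortho-selective C-alkylation of a sodium phenoxide, carried out twice in one flask (first to 24, then to 25), in which the tight ion aggregates in a non-polar solvent steer SN2 attack of the allylic bromide to the ring carbon next to oxygen while bromine blocks the para position.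

Step 11
Reactants: 25 4-bromo-2,6-bis(3-methylbut-2-en-1-yl)phenol
Product: 26 [4-bromo-2,6-bis(3-methylbut-2-en-1-yl)phenoxy](tert-butyl)dimethylsilane
Conditions: TBSCl, imidazole, DMF, 40 °C
Reagents that add atoms: tert-butyldimethylsilyl chloride, CC(C)(C)[Si](C)(C)Cl
Why: Imidazole-promoted O-silylation of the phenol, which masks the acidic proton before metalation and keeps the later flavanone from opening through a 4'-phenoxide.

Step 12
Reactants: 26 [4-bromo-2,6-bis(3-methylbut-2-en-1-yl)phenoxy](tert-butyl)dimethylsilane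
Product: 29 [4-(TBSO)-3,5-bis(3-methylbut-2-en-1-yl)phenyl]boronic acid, via aryllithium 27 (not isolated), via lithium triisopropoxyborate 28 (not isolated)
Conditions: n-BuLi, THF, −78 °C; B(OiPr)3, −78 °C to rt; 1 M aqueous HCl, 0 °C, brief
Reagents that add atoms: triisopropyl borate, CC(C)OB(OC(C)C)OC(C)C; water, O
Why: Bromine–lithium exchange, electrophilic borylation of the aryllithium and hydrolysis of the borate, with the silyloxy group para to the metalated carbon so that no silyl migration can occur.

Step 13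
Reactants: 21 8-[(2R)-2-(TBSO)-3-methylbut-3-en-1-yl]-7-(TIPSO)-4H-chromen-4-one; 29 [4-(TBSO)-3,5-bis(3-methylbut-2-en-1-yl)phenyl]boronic acid
Product: 30 (2S)-2-[4-(TBSO)-3,5-bis(3-methylbut-2-en-1-yl)phenyl]-8-[(2R)-2-(TBSO)-3-methylbut-3-en-1-yl]-7-(TIPSO)-2,3-dihydro-4H-chromen-4-one
Conditions: [Rh(OH)(cod)]2 (2.5 mol %), (S)-MeO-F12-BIPHEP [(S)-2,2'-bis[bis(3,4,5-trifluorophenyl)phosphino]-6,6'-dimethoxy-1,1'-biphenyl, 5.5 mol %], 29 (2.5 equiv), CH2Cl2/H2O, 20 °C
Reagents that add atoms: none
Why: Rhodium-catalysed asymmetric 1,4-addition of an arylboronic acid to a chromone (Hayashi–Miyaura reaction), in which the aryl–rhodium species carrying the S-configured bisphosphine inserts the C2=C3 bond with aryl delivery to the Re face of C2 to give the 2S centre, and water protonates the rhodium enolate under base-free conditions that do not reopen the pyranone.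

Step 14
Reactants: 30 (2S)-2-[4-(TBSO)-3,5-bis(3-methylbut-2-en-1-yl)phenyl]-8-[(2R)-2-(TBSO)-3-methylbut-3-en-1-yl]-7-(TIPSO)-2,3-dihydro-4H-chromen-4-one
Product: 31 (2S)-7-hydroxy-2-[4-hydroxy-3,5-bis(3-methylbut-2-en-1-yl)phenyl]-8-[(2R)-2-hydroxy-3-methylbut-3-en-1-yl]-2,3-dihydro-4H-chromen-4-one (CNP0127055.2)
Conditions: HF·pyridine, pyridine, THF, 0 °C to rt; pH 7 phosphate buffer quench
Reagents that add atoms: none
Why: Fluoride-driven cleavage of all three silyl ethers, run in pyridine-buffered HF so that no phenoxide forms and C2 is not scrambled by retro-oxa-Michael ring opening, while the medium is too weakly acidic to cyclise the prenyl groups or ionise the allylic alcohol.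

Compound list
1 | methacrolein (2-methylprop-2-enal) | C=C(C)C=O | starting material
2 | pinacol borate ester of 3 (not isolated) | C=C(C)[C@H](OB1OC(C)(C)C(C)(C)O1)CC#C | intermediate
3 | (3R)-2-methylhex-1-en-5-yn-3-ol | C=C(C)[C@H](O)CC#C | intermediate
4 | tert-butyl(dimethyl){[(3R)-2-methylhex-1-en-5-yn-3-yl]oxy}silane | C=C(C)[C@H](O[Si](C)(C)C(C)(C)C)CC#C | intermediate
5 | lithium acetylide of 4 (not isolated) | C=C(C)[C@H](O[Si](C)(C)C(C)(C)C)CC#C[Li] | intermediate
6 | lithium (4R)-4-(TBSO)-5-methylhex-5-en-1-yn-1-olate, lithium ynolate (not isolated) | C=C(C)[C@H](O[Si](C)(C)C(C)(C)C)CC#C[O-].[Li+] | intermediate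
7 | (4R)-4-(TBSO)-5-methyl-1-(TIPSO)hex-5-en-1-yne | C=C(C)[C@H](O[Si](C)(C)C(C)(C)C)CC#CO[Si](C(C)C)(C(C)C)C(C)C | intermediate
8 | methyl vinyl ketone (but-3-en-2-one) | C=CC(C)=O | starting material
9 | lithium buta-1,3-dien-2-olate, lithium dienolate (not isolated) | [Li+].[O-]C(=C)C=C | intermediate
10 | 1,1,1-trifluorohex-5-ene-2,4-dione | C=CC(=O)CC(=O)C(F)(F)F | intermediate
11 | 1-diazobut-3-en-2-one | C=CC(=O)C=[N+]=[N-] | intermediate
12 | vinylketene, buta-1,3-dien-1-one (not isolated) | C=CC=C=O | intermediate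
13 | 2-[(2R)-2-(TBSO)-3-methylbut-3-en-1-yl]-3-(TIPSO)-4-vinylcyclobut-2-en-1-one, both C4 epimers (not isolated) | C=C(C)[C@H](O[Si](C)(C)C(C)(C)C)CC1=C(O[Si](C(C)C)(C(C)C)C(C)C)C(C=C)C1=O | intermediate
14 | 2-[(2R)-2-(TBSO)-3-methylbut-3-en-1-yl]-3-(TIPSO)hexa-1,3,5-trien-1-one, ketene carbon cis to vinyl (not isolated) | C=C(C)[C@H](O[Si](C)(C)C(C)(C)C)CC(=C=O)/C(O[Si](C(C)C)(C(C)C)C(C)C)=C\C=C | intermediate
15 | 2-[(2R)-2-(TBSO)-3-methylbut-3-en-1-yl]-3-(TIPSO)cyclohexa-2,4-dien-1-one (not isolated) | C=C(C)[C@H](O[Si](C)(C)C(C)(C)C)CC1=C(O[Si](C(C)C)(C(C)C)C(C)C)C=CCC1=O | intermediate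
16 | 2-[(2R)-2-(TBSO)-3-methylbut-3-en-1-yl]-3-(TIPSO)phenol | C=C(C)[C@H](O[Si](C)(C)C(C)(C)C)Cc1c(O)cccc1O[Si](C(C)C)(C(C)C)C(C)C | intermediate
17 | 2-hydroxy-3-[(2R)-2-(TBSO)-3-methylbut-3-en-1-yl]-4-(TIPSO)benzaldehyde | C=C(C)[C@H](O[Si](C)(C)C(C)(C)C)Cc1c(O)c(C=O)ccc1O[Si](C(C)C)(C(C)C)C(C)C | intermediate
18 | 1-{2-hydroxy-3-[(2R)-2-(TBSO)-3-methylbut-3-en-1-yl]-4-(TIPSO)phenyl}prop-2-yn-1-ol, both carbinol epimers | C=C(C)[C@H](O[Si](C)(C)C(C)(C)C)Cc1c(O)c(C(O)C#C)ccc1O[Si](C(C)C)(C(C)C)C(C)C | intermediate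
19 | 1-{2-hydroxy-3-[(2R)-2-(TBSO)-3-methylbut-3-en-1-yl]-4-(TIPSO)phenyl}prop-2-yn-1-one, ynone (not isolated) | C=C(C)[C@H](O[Si](C)(C)C(C)(C)C)Cc1c(O)c(C(=O)C#C)ccc1O[Si](C(C)C)(C(C)C)C(C)C | intermediate
20 | (E)-3-(diethylamino)-1-{2-hydroxy-3-[(2R)-2-(TBSO)-3-methylbut-3-en-1-yl]-4-(TIPSO)phenyl}prop-2-en-1-one, enaminone (not isolated) | C=C(C)[C@H](O[Si](C)(C)C(C)(C)C)Cc1c(O)c(C(=O)/C=C/N(CC)CC)ccc1O[Si](C(C)C)(C(C)C)C(C)C | intermediate
21 | 8-[(2R)-2-(TBSO)-3-methylbut-3-en-1-yl]-7-(TIPSO)-4H-chromen-4-one | C=C(C)[C@H](O[Si](C)(C)C(C)(C)C)Cc1c(O[Si](C(C)C)(C(C)C)C(C)C)ccc2c(=O)ccoc12 | intermediate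
22 | 4-bromophenol | Oc1ccc(Br)cc1 | starting material
23 | prenyl bromide (1-bromo-3-methylbut-2-ene) | CC(C)=CCBr | starting material
24 | 4-bromo-2-(3-methylbut-2-en-1-yl)phenol (not isolated) | CC(C)=CCc1cc(Br)ccc1O | intermediate
25 | 4-bromo-2,6-bis(3-methylbut-2-en-1-yl)phenol | CC(C)=CCc1cc(Br)cc(CC=C(C)C)c1O | intermediate
26 | [4-bromo-2,6-bis(3-methylbut-2-en-1-yl)phenoxy](tert-butyl)dimethylsilane | CC(C)=CCc1cc(Br)cc(CC=C(C)C)c1O[Si](C)(C)C(C)(C)C | intermediate
27 | [4-(TBSO)-3,5-bis(3-methylbut-2-en-1-yl)phenyl]lithium, aryllithium (not isolated) | [Li]c1cc(CC=C(C)C)c(O[Si](C)(C)C(C)(C)C)c(CC=C(C)C)c1 | intermediate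
28 | lithium [4-(TBSO)-3,5-bis(3-methylbut-2-en-1-yl)phenyl]triisopropoxyborate (not isolated) | [Li+].CC(C)O[B-](OC(C)C)(OC(C)C)c1cc(CC=C(C)C)c(O[Si](C)(C)C(C)(C)C)c(CC=C(C)C)c1 | intermediate
29 | [4-(TBSO)-3,5-bis(3-methylbut-2-en-1-yl)phenyl]boronic acid | OB(O)c1cc(CC=C(C)C)c(O[Si](C)(C)C(C)(C)C)c(CC=C(C)C)c1 | intermediate
30 | (2S)-2-[4-(TBSO)-3,5-bis(3-methylbut-2-en-1-yl)phenyl]-8-[(2R)-2-(TBSO)-3-methylbut-3-en-1-yl]-7-(TIPSO)-2,3-dihydro-4H-chromen-4-one | C=C(C)[C@H](O[Si](C)(C)C(C)(C)C)Cc1c(O[Si](C(C)C)(C(C)C)C(C)C)ccc2c1O[C@H](c1cc(CC=C(C)C)c(O[Si](C)(C)C(C)(C)C)c(CC=C(C)C)c1)CC2=O | intermediate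
31 | (2S)-7-hydroxy-2-[4-hydroxy-3,5-bis(3-methylbut-2-en-1-yl)phenyl]-8-[(2R)-2-hydroxy-3-methylbut-3-en-1-yl]-2,3-dihydro-4H-chromen-4-one | C=C(C)[C@H](O)Cc1c(O)ccc2c1O[C@H](c1cc(CC=C(C)C)c(O)c(CC=C(C)C)c1)CC2=O | target

Total step count: 14. Longest linear sequence: 9 steps (steps 1, 2, 3, 6, 7, 8, 9, 13, 14).

Steps most likely to fail

Step 6. The unsubstituted diazo enone may be lost before it is photolysed, by dipolar addition of one molecule to the enone of another or by polymerisation. The vinylketene may also dimerise or acylate the product phenol, and the phenol may undergo secondary photoreactions at 254 nm. The fallback sets out from siloxyalkyne 7 and generates the same ketene thermally, without a diazo compound or light. Cyclobutenone F1, obtained by dehydrobromination of commercial 3-bromocyclobutanone with Bu3N, would be heated with 7 in toluene at 80 °C. Reversible four-electron ring opening of F1 gives vinylketene 12, which 7 captures, and the sequence runs on through 13, 14 and 15 to phenol 16, where the route is rejoined. This also removes the need for steps 4 and 5.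

Step 13. Facial discrimination in the aryl transfer to the donor-substituted, 8-substituted chromone may be insufficient, and protodeboronation or a second 1,2-addition to the product ketone may compete. The fallback sets out from chromone 21 and boronic acid 29 and replaces catalyst-controlled addition by a catalyst-controlled kinetic resolution. Aryl addition with [Rh(OH)(cod)]2 and no chiral ligand (dioxane/H2O) would give 30 together with its (2R)-epimer F2. Noyori-type asymmetric transfer hydrogenation of the mixture (RuCl(p-cymene)[(R,R)-TsDPEN], HCO2H/Et3N) should reduce only the matched (2R)-ketone, to the cis-(2R,4R)-flavan-4-ol F3. The mismatched (2S)-ketone 30 remains, is separated from the alcohol by chromatography, and the route is rejoined at 30.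

Step 10. O-alkylation may compete with C-alkylation, the reaction may stop at the mono-prenyl stage, and over-alkylation to dienones is possible. The fallback sets out from 4-bromophenol 22 and installs both chains by sigmatropic rearrangement. O-allylation (allyl bromide, K2CO3, acetone) would give allyl 4-bromophenyl ether F4, and aromatic Claisen rearrangement (N,N-diethylaniline, 190 °C) 2-allyl-4-bromophenol F5. A second O-allylation to the allyl ether F6 and a second Claisen rearrangement would give 2,6-diallyl-4-bromophenol F7. Twofold olefin cross-metathesis with 2-methylbut-2-ene (second-generation Grubbs catalyst, CH2Cl2, 40 °C) then converts both allyl groups into prenyl groups and rejoins the route at 25.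

Further compounds
F1 | step 6 | cyclobut-2-en-1-one | O=C1C=CC1
F2 | step 13 | (2R)-2-[4-(TBSO)-3,5-bis(3-methylbut-2-en-1-yl)phenyl]-8-[(2R)-2-(TBSO)-3-methylbut-3-en-1-yl]-7-(TIPSO)-2,3-dihydro-4H-chromen-4-one | C=C(C)[C@H](O[Si](C)(C)C(C)(C)C)Cc1c(O[Si](C(C)C)(C(C)C)C(C)C)ccc2c1O[C@@H](c1cc(CC=C(C)C)c(O[Si](C)(C)C(C)(C)C)c(CC=C(C)C)c1)CC2=O
F3 | step 13 | (2R,4R)-2-[4-(TBSO)-3,5-bis(3-methylbut-2-en-1-yl)phenyl]-8-[(2R)-2-(TBSO)-3-methylbut-3-en-1-yl]-7-(TIPSO)-3,4-dihydro-2H-chromen-4-ol | C=C(C)[C@H](O[Si](C)(C)C(C)(C)C)Cc1c(O[Si](C(C)C)(C(C)C)C(C)C)ccc2c1O[C@@H](c1cc(CC=C(C)C)c(O[Si](C)(C)C(C)(C)C)c(CC=C(C)C)c1)C[C@H]2O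
F4 | step 10 | 1-bromo-4-(prop-2-en-1-yloxy)benzene | C=CCOc1ccc(Br)cc1
F5 | step 10 | 4-bromo-2-(prop-2-en-1-yl)phenol | C=CCc1cc(Br)ccc1O
F6 | step 10 | 4-bromo-2-(prop-2-en-1-yl)-1-(prop-2-en-1-yloxy)benzene | C=CCOc1ccc(Br)cc1CC=C
F7 | step 10 | 4-bromo-2,6-di(prop-2-en-1-yl)phenol | C=CCc1cc(Br)cc(CC=C)c1O
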